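**Plan**

- Numbering: ring A is the guaiacyl ring and ring B the acetosyringone ring. The chain is C7 (benzylic carbinol on ring A), C8 (bears the ring B oxygen) and C9 (CH2OH).
- Retrosynthesis: the C9 alcohol goes back to an ethyl ester, the acetyl group to a dioxolane and the ring A phenol to an acetate. The C8–O(ring B) and C7–C8 bonds are then cut together, leaving a phenol, an aryl aldehyde and ethyl diazoacetate.
- Enabling feature: C8 is bonded to the ring B phenol oxygen, to the carboxyl-level carbon C9 and to the carbinol carbon C7. This is the substitution pattern of a carbene carbon that has taken up a phenol O–H and then an aldehyde.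
- Forward: two one-step protections (ketal on ring B, acetate on ring A), then the three pieces are joined into the open chain in one step with no ring formed, then ester reduction with loss of the acetate, then ketal hydrolysis.
- Stereochemistry: C7 and C8 are both created in the three-component step under a chiral phosphoric acid, as the erythro (2R,3R) ester, which is (7R,8S) in the target. The last two steps touch neither centre.

Key step: step 3

Assumption: one enantiomer of 3,3'-bis(2,4,6-triisopropylphenyl)-1,1'-binaphthyl-2,2'-diyl hydrogen phosphate is taken to lead to the (2R,3R) ester; the sense of induction cannot be derived from a close analogue, and is to be established on the first run.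

**Step 1**
Reactants: 1 acetosyringone, 1-(4-hydroxy-3,5-dimethoxyphenyl)ethan-1-one
Product: 2 2,6-dimethoxy-4-(2-methyl-1,3-dioxolan-2-yl)phenol
Conditions: HOCH2CH2OH (5 equiv), p-toluenesulfonic acid monohydrate (5 mol%), toluene, reflux, Dean–Stark trap; Et3N quench; chromatography on Et3N-deactivated silica
Reagents that add atoms: ethylene glycol, OCCO
Why: Acid-catalysed ketalisation (dioxolane formation) of an aryl methyl ketone, driven by azeotropic removal of water, should leave the phenol untouched, and the basic quench keeps the electron-rich, acid-labile ketal from reverting.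

**Step 2**
Reactants: 3 vanillin, 4-hydroxy-3-methoxybenzaldehyde
Product: 4 4-formyl-2-methoxyphenyl acetate (vanillin acetate)
Conditions: Ac2O, pyridine, rt
Reagents that add atoms: acetic anhydride, CC(=O)OC(C)=O
Why: Pyridine-mediated O-acetylation of a phenol is routine, and the acetate turns the para donor into a weak acceptor, which makes the formyl group a better electrophile for step 3 and can be removed by hydride later.

**Step 3**
Reactants: 2 2,6-dimethoxy-4-(2-methyl-1,3-dioxolan-2-yl)phenol; 4 4-formyl-2-methoxyphenyl acetate; 5 ethyl diazoacetate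
Product: 8 ethyl (2R,3R)-3-(4-acetoxy-3-methoxyphenyl)-2-[2,6-dimethoxy-4-(2-methyl-1,3-dioxolan-2-yl)phenoxy]-3-hydroxypropanoate, via oxonium ylide 6 (not isolated), via enol 7 (not isolated)
Conditions: Rh2(OAc)4 (2 mol%), 3,3'-bis(2,4,6-triisopropylphenyl)-1,1'-binaphthyl-2,2'-diyl hydrogen phosphate (10 mol%, enantiomer giving the (2R,3R) ester), 4 Å molecular sieves, CH2Cl2, −20 °C; 5 (1.5 equiv) added by syringe pump to 2 (1 equiv) and 4 (2 equiv)
Reagents that add atoms: none
Why: Proposed new method: Rh2(OAc)4 should expel N2 from 5 and pass the metal-bound carbene carbon to the phenol oxygen of 2, giving oxonium ylide 6, which by a cyclic 1,3-proton transfer becomes enol 7 (drawn as the E isomer that this transfer implies); 7 then adds through its nucleophilic carbon to the formyl carbon of 4 while the enol O–H and the aldehyde oxygen are both hydrogen-bonded to the phosphoric acid, so that the C8–O and C7–C8 bonds form in one flask. The closest known reaction type is the three-component aldol-type trapping of alcohol-derived oxonium ylides from aryl diazoacetates by aldehydes under Rh2(OAc)4 and a chiral acid co-catalyst; a phenol as the O–H partner combined with an acceptor-only diazo ester has not been shown. No ring closes. C2 and C3 of the ester (C8 and C7 of the target) are both set in the C–C bond-forming event by the chiral phosphoric acid alone, whose 3,3'-aryl groups are expected to fix which face of 7 meets which face of 4 in the hydrogen-bonded cyclic transition state and to keep the bulky aryloxy group and the aldehyde aryl group apart, which corresponds to the erythro (2R,3R) isomer. The step needs aldol trapping to outrun the 1,2-proton shift that would end in simple O–H insertion, and this is served by the acceptor acetate para to the formyl group of 4, by the excess of 4, by slow addition of 5 and by the low temperature. Chemoselectivity of the carbene for the phenol O–H over the ketal oxygens, the aldehyde oxygen and the arenes is expected from the high rate of O–H capture.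

**Step 4**
Reactants: 8 ethyl (2R,3R)-3-(4-acetoxy-3-methoxyphenyl)-2-[2,6-dimethoxy-4-(2-methyl-1,3-dioxolan-2-yl)phenoxy]-3-hydroxypropanoate
Product: 9 (1R,2S)-2-[2,6-dimethoxy-4-(2-methyl-1,3-dioxolan-2-yl)phenoxy]-1-(4-hydroxy-3-methoxyphenyl)propane-1,3-diol
Conditions: LiBH4 (4 equiv), THF, 0 °C → rt; pH 7 phosphate buffer quench
Reagents that add atoms: none
Why: Hydride reduction of an ester by LiBH4 should convert the α-aryloxy ester into the primary alcohol and at the same time cleave the more electrophilic aryl acetate reductively, while the ketal is inert and neither stereocentre is involved (the C8 descriptor changes from R to S only because CH2OH ranks below the carbinol carbon).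

**Step 5**
Reactants: 9 (1R,2S)-2-[2,6-dimethoxy-4-(2-methyl-1,3-dioxolan-2-yl)phenoxy]-1-(4-hydroxy-3-methoxyphenyl)propane-1,3-diol
Product: 10 1-(4-{[(1R,2S)-1,3-dihydroxy-1-(4-hydroxy-3-methoxyphenyl)propan-2-yl]oxy}-3,5-dimethoxyphenyl)ethan-1-one (CNP0242981.1)
Conditions: pyridinium p-toluenesulfonate (0.2 equiv), THF–H2O (4:1), rt (40 °C if conversion stalls)
Reagents that add atoms: water, O
Why: Acid-catalysed ketal hydrolysis should be fast here because the oxocarbenium ion is stabilised by the para ether oxygen of ring B, so a buffered pyridinium acid should free the acetyl group without ionising the p-hydroxybenzylic C7–OH or disturbing either stereocentre.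

**Compound list**

1 | acetosyringone, 1-(4-hydroxy-3,5-dimethoxyphenyl)ethan-1-one | CC(=O)c1cc(OC)c(O)c(OC)c1 | starting material
2 | 2,6-dimethoxy-4-(2-methyl-1,3-dioxolan-2-yl)phenol | COc1cc(C2(C)OCCO2)cc(OC)c1O | intermediate
3 | vanillin, 4-hydroxy-3-methoxybenzaldehyde | COc1cc(C=O)ccc1O | starting material
4 | 4-formyl-2-methoxyphenyl acetate (vanillin acetate) | COc1cc(C=O)ccc1OC(C)=O | intermediate
5 | ethyl diazoacetate | CCOC(=O)C=[N+]=[N-] | starting material
6 | protic oxonium ylide from 2 and the carbene of 5, ethyl 2-{[2,6-dimethoxy-4-(2-methyl-1,3-dioxolan-2-yl)phenyl]oxonio}acetate C-ylide, not isolated | CCOC(=O)[CH-][OH+]c1c(OC)cc(C2(C)OCCO2)cc1OC | intermediate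
7 | enol, (E)-2-[2,6-dimethoxy-4-(2-methyl-1,3-dioxolan-2-yl)phenoxy]-1-ethoxyethen-1-ol, not isolated | CCO/C(O)=C/Oc1c(OC)cc(C2(C)OCCO2)cc1OC | intermediate
8 | ethyl (2R,3R)-3-(4-acetoxy-3-methoxyphenyl)-2-[2,6-dimethoxy-4-(2-methyl-1,3-dioxolan-2-yl)phenoxy]-3-hydroxypropanoate | COc1cc([C@@H](O)[C@H](C(=O)OCC)Oc2c(OC)cc(C3(C)OCCO3)cc2OC)ccc1OC(C)=O | intermediate
9 | (1R,2S)-2-[2,6-dimethoxy-4-(2-methyl-1,3-dioxolan-2-yl)phenoxy]-1-(4-hydroxy-3-methoxyphenyl)propane-1,3-diol | COc1cc([C@@H](O)[C@H](CO)Oc2c(OC)cc(C3(C)OCCO3)cc2OC)ccc1O | intermediate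
10 | 1-(4-{[(1R,2S)-1,3-dihydroxy-1-(4-hydroxy-3-methoxyphenyl)propan-2-yl]oxy}-3,5-dimethoxyphenyl)ethan-1-one | COc1cc([C@@H](O)[C@H](CO)Oc2c(OC)cc(C(C)=O)cc2OC)ccc1O | target

**Count**

Total steps: 5. Longest linear sequence: 4 steps (step 1 or step 2, then steps 3, 4 and 5).

**Steps most likely to fail**

1. Step 3 (proposed new method). The proton shift that turns the ylide or enol into the plain O–H insertion product may outrun capture by the aldehyde, or capture may occur with poor diastereo- and enantiofacial control. The fallback sets out from 2 and 4, comes back at 8, and gives up catalytic asymmetric induction for known chemistry. Phenol 2 is O-alkylated with ethyl bromoacetate (K2CO3, acetone, reflux; Williamson ether synthesis) to ethyl 2-[2,6-dimethoxy-4-(2-methyl-1,3-dioxolan-2-yl)phenoxy]acetate F1. Its lithium enolate (LiN(iPr)2, THF, −78 °C) is added to 4 in the aldol reaction that is the standard entry to arylglycerol β-aryl ethers. This is expected to favour the erythro pair, that is 8 together with its enantiomer ethyl (2S,3S)-3-(4-acetoxy-3-methoxyphenyl)-2-[2,6-dimethoxy-4-(2-methyl-1,3-dioxolan-2-yl)phenoxy]-3-hydroxypropanoate F2. The minor threo diastereomers are removed by chromatography, and 8 is separated from F2 by preparative HPLC on a cellulose tris(3,5-dimethylphenylcarbamate) stationary phase.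

2. Step 1. The ketone is deactivated by conjugation with the free para hydroxyl, so ketalisation may stall, and the electron-rich ketal may revert during work-up or purification. The fallback sets out from 1 and comes back at 2. Compound 1 is acetylated (Ac2O, pyridine, rt) to 4-acetyl-2,6-dimethoxyphenyl acetate F3, in which the ketone is no longer deactivated. F3 is ketalised under aprotic Noyori conditions (1,2-bis(trimethylsilyloxy)ethane, trimethylsilyl trifluoromethanesulfonate cat., CH2Cl2, −78 °C, pyridine quench) to 2,6-dimethoxy-4-(2-methyl-1,3-dioxolan-2-yl)phenyl acetate F4. Methanolysis of the aryl acetate (K2CO3, MeOH, rt) then returns phenol 2.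

3. Step 5. Acid may ionise the benzylic C7 carbinol, assisted by the free para hydroxyl of ring A, before the ketal is fully cleaved, leading to loss of configuration at C7 (erythro to threo drift) or solvolysis. The fallback sets out from 9 and comes back at 10. The phenol of 9 is acetylated selectively through its phenoxide (Ac2O, aqueous NaOH, THF, 0 °C; Schotten–Baumann conditions) to 4-[(1R,2S)-2-[2,6-dimethoxy-4-(2-methyl-1,3-dioxolan-2-yl)phenoxy]-1,3-dihydroxypropyl]-2-methoxyphenyl acetate F5. With the para oxygen acylated the benzylic position is far less prone to ionise, so the ketal can be hydrolysed (pyridinium p-toluenesulfonate, THF–H2O, rt to 40 °C) to 4-[(1R,2S)-2-(4-acetyl-2,6-dimethoxyphenoxy)-1,3-dihydroxypropyl]-2-methoxyphenyl acetate F6. Methanolysis of the aryl acetate under non-acidic conditions (K2CO3 cat., MeOH, 0 °C) then gives 10.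

**Further compounds**

F1 | step 3 | ethyl 2-[2,6-dimethoxy-4-(2-methyl-1,3-dioxolan-2-yl)phenoxy]acetate | CCOC(=O)COc1c(OC)cc(C2(C)OCCO2)cc1OC
F2 | step 3 | ethyl (2S,3S)-3-(4-acetoxy-3-methoxyphenyl)-2-[2,6-dimethoxy-4-(2-methyl-1,3-dioxolan-2-yl)phenoxy]-3-hydroxypropanoate | COc1cc([C@H](O)[C@@H](C(=O)OCC)Oc2c(OC)cc(C3(C)OCCO3)cc2OC)ccc1OC(C)=O
F3 | step 1 | 4-acetyl-2,6-dimethoxyphenyl acetate | CC(=O)Oc1c(OC)cc(C(C)=O)cc1OC
F4 | step 1 | 2,6-dimethoxy-4-(2-methyl-1,3-dioxolan-2-yl)phenyl acetate | CC(=O)Oc1c(OC)cc(C2(C)OCCO2)cc1OC
F5 | step 5 | 4-[(1R,2S)-2-[2,6-dimethoxy-4-(2-methyl-1,3-dioxolan-2-yl)phenoxy]-1,3-dihydroxypropyl]-2-methoxyphenyl acetate | COc1cc([C@@H](O)[C@H](CO)Oc2c(OC)cc(C3(C)OCCO3)cc2OC)ccc1OC(C)=O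
F6 | step 5 | 4-[(1R,2S)-2-(4-acetyl-2,6-dimethoxyphenoxy)-1,3-dihydroxypropyl]-2-methoxyphenyl acetate | COc1cc([C@@H](O)[C@H](CO)Oc2c(OC)cc(C(C)=O)cc2OC)ccc1OC(C)=O
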